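## Retrosynthetic overview

1. The oxirane is the only ring to be made and it is made last: enantioselective oxygen-atom transfer (non-haem iron/H2O2, oxygenase-like) to the 1,1-disubstituted alkene of the fully acylated 10-acetoxy-8,9-dehydrothymol sets the single (S) centre directly in the target.
2. The allylic acetate comes from allylic C–H hydroxylation of the isopropenyl arene (the 8,9-dehydrothymol stage) and acetylation in the same flask, in the biosynthetic order: dehydro stage, C-10 oxygenation, epoxidation.
3. The isopropenyl group is attached by Suzuki–Miyaura coupling of an aryl bromide with isopropenylboronic acid pinacol ester.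
4. The two esters on the bromoarene are told apart without protecting groups: a lipase acylates only the benzylic alcohol, then an acid chloride acylates the phenol. The benzene ring is bought.

Assumption: 2-bromo-5-(hydroxymethyl)phenol is taken as a catalogue starting material, and the target SMILES is read as the (S)-configured oxirane carbon (priorities: ring O > CH2OAc > ring CH2 > aryl).

Abbreviations: Me2N-PDP = (2S,2'S)-1,1'-bis[(4-dimethylaminopyridin-2-yl)methyl]-2,2'-bipyrrolidine for the (S,S) form; dppf = 1,1'-bis(diphenylphosphino)ferrocene; DIPT = diisopropyl tartrate; SPhos = 2-dicyclohexylphosphino-2',6'-dimethoxybiphenyl.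

## Route

Step 1
Reactants: 1 2-bromo-5-(hydroxymethyl)phenol
Product: 2 (4-bromo-3-hydroxyphenyl)methyl pentanoate
Conditions: vinyl pentanoate (3 equiv), immobilised Candida antarctica lipase B, MTBE, 40 °C
Reagents that add atoms: vinyl pentanoate, CCCCC(=O)OC=C
Why: Lipase-catalysed irreversible transesterification with an enol ester acylates only the primary benzylic hydroxyl and leaves the phenol free, so the two hydroxyls are differentiated without a protecting group; no stereocentre is formed.

Step 2
Reactants: 2 (4-bromo-3-hydroxyphenyl)methyl pentanoate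
Product: 3 [4-bromo-3-(2-methylpropanoyloxy)phenyl]methyl pentanoate
Conditions: iPrCOCl (1.2 equiv), Et3N (1.5 equiv), DMAP (5 mol %), CH2Cl2, 0 °C to rt
Reagents that add atoms: 2-methylpropanoyl chloride, CC(C)C(Cl)=O
Why: DMAP-catalysed O-acylation of the only remaining hydroxyl, the ortho-bromophenol, with an acid chloride; the alkyl ester is inert and no stereocentre is formed.

Step 3
Reactants: 3 [4-bromo-3-(2-methylpropanoyloxy)phenyl]methyl pentanoate; 4 4,4,5,5-tetramethyl-2-(prop-1-en-2-yl)-1,3,2-dioxaborolane (isopropenylboronic acid pinacol ester)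
Product: 5 [3-(2-methylpropanoyloxy)-4-(prop-1-en-2-yl)phenyl]methyl pentanoate
Conditions: Pd(dppf)Cl2 (3 mol %), CsF (3 equiv), anhydrous 1,4-dioxane, 80 °C
Reagents that add atoms: none
Why: Suzuki–Miyaura coupling with anhydrous fluoride activation of the boronate avoids aqueous base, so the aryl and benzylic esters survive; the product is the 8,9-dehydrothymol stage and has no stereocentre.

Step 4
Reactants: 5 [3-(2-methylpropanoyloxy)-4-(prop-1-en-2-yl)phenyl]methyl pentanoate
Product: 7 [4-(3-acetoxyprop-1-en-2-yl)-3-(2-methylpropanoyloxy)phenyl]methyl pentanoate, via allylic alcohol 6 (not isolated)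
Conditions: SeO2 (30 mol %), tBuOOH (1.5 equiv, in decane), CH2Cl2, rt; then Ac2O (4 equiv), pyridine, DMAP (cat.), 0 °C
Reagents that add atoms: tert-butyl hydroperoxide, CC(C)(C)OO (oxygen relayed by the catalytic SeO2); acetic anhydride, CC(=O)OC(C)=O
Why: Riley allylic oxidation in its catalytic SeO2/tBuOOH form (ene reaction, then [2,3]-sigmatropic shift) can only attack the isopropenyl methyl group, the sole allylic C–H site, and acetylating the primary alcohol in the same flask forestalls migration of the neighbouring aryl isobutyryl group; no stereocentre is formed.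

Step 5
Reactants: 7 [4-(3-acetoxyprop-1-en-2-yl)-3-(2-methylpropanoyloxy)phenyl]methyl pentanoate
Product: 8 [4-[(2S)-2-(acetoxymethyl)oxiran-2-yl]-3-(2-methylpropanoyloxy)phenyl]methyl pentanoate (CNP0107520.1)
Conditions: Fe(OTf)2((S,S)-Me2N-PDP) (3 mol %), N-(1,8-naphthaloyl)-L-isoleucine (4 mol %), 30% aq H2O2 (2 equiv, slow addition), MeCN, −30 °C
Reagents that add atoms: hydrogen peroxide, OO
Why: Proposed new method: the closest known reaction type is the non-haem iron/H2O2/carboxylic-acid asymmetric epoxidation of α-alkylstyrenes, here extended to an α-(acetoxymethyl)styrene with an ortho acyloxy group; the amino acid co-ligand assists heterolysis of the iron hydroperoxide (from the divalent iron precatalyst) to an electrophilic iron–oxo carboxylate that transfers oxygen to the C=C far faster than to the deactivated C–H bonds, and the C2-symmetric ligand pocket tells the aryl flank from the CH2OAc flank to set the (S) centre directly in the target; the sense of induction on this substrate cannot be predicted, so the first run is assayed by chiral HPLC against the sample from the directed-epoxidation fallback and the (R,R)-ligand/D-amino acid pair is used if the (R)-epoxide predominates.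

## Compound list

1 | 2-bromo-5-(hydroxymethyl)phenol | OCc1ccc(Br)c(O)c1 | starting material
2 | (4-bromo-3-hydroxyphenyl)methyl pentanoate | CCCCC(=O)OCc1ccc(Br)c(O)c1 | intermediate
3 | [4-bromo-3-(2-methylpropanoyloxy)phenyl]methyl pentanoate | CCCCC(=O)OCc1ccc(Br)c(OC(=O)C(C)C)c1 | intermediate
4 | 4,4,5,5-tetramethyl-2-(prop-1-en-2-yl)-1,3,2-dioxaborolane | CC(=C)B1OC(C)(C)C(C)(C)O1 | starting material
5 | [3-(2-methylpropanoyloxy)-4-(prop-1-en-2-yl)phenyl]methyl pentanoate | CCCCC(=O)OCc1ccc(C(C)=C)c(OC(=O)C(C)C)c1 | intermediate
6 | [4-(3-hydroxyprop-1-en-2-yl)-3-(2-methylpropanoyloxy)phenyl]methyl pentanoate | CCCCC(=O)OCc1ccc(C(=C)CO)c(OC(=O)C(C)C)c1 | intermediate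
7 | [4-(3-acetoxyprop-1-en-2-yl)-3-(2-methylpropanoyloxy)phenyl]methyl pentanoate | CCCCC(=O)OCc1ccc(C(=C)COC(C)=O)c(OC(=O)C(C)C)c1 | intermediate
8 | [4-[(2S)-2-(acetoxymethyl)oxiran-2-yl]-3-(2-methylpropanoyloxy)phenyl]methyl pentanoate | CCCCC(=O)OCc1ccc([C@@]2(COC(C)=O)CO2)c(OC(=O)C(C)C)c1 | target

## Count and risks

Total step count: 5. Longest linear sequence: 5 (1 → 2 → 3 → 5 → 7 → 8).

**Step 5** is the most likely to fail. The enantioselectivity and the sense of induction on an ortho-substituted α-(acetoxymethyl)styrene are unknown, and the tertiary benzylic epoxide is acid-sensitive. The fallback replaces catalyst control by substrate direction. It sets out from the allylic alcohol 6, obtained by stopping step 4 before the anhydride is added. Titanium–tartrate directed epoxidation (Ti(OiPr)4, D-(−)-DIPT, tBuOOH, 4 Å molecular sieves, CH2Cl2, −20 °C) gives [4-[(2R)-2-(hydroxymethyl)oxiran-2-yl]-3-(2-methylpropanoyloxy)phenyl]methyl pentanoate F1. D-(−)-tartrate is the antipode of the L-(+)-tartrate that gives (S)-2-methylglycidol from methallyl alcohol, so with aryl in place of methyl it gives the (2R)-alcohol. Acetylation in the same flask (Ac2O, Et3N, DMAP, −20 °C) leaves the centre untouched but ranks CH2OAc above the ring CH2, so the (2R)-alcohol is the (S)-acetate and the route comes back at 8.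

**Step 4** may stall or over-oxidise to the 2-arylacrolein, and free 6 can take over the neighbouring isobutyryl group. The fallback brings the oxygenated three-carbon unit in by a coupling of reversed polarity instead of a C–H oxidation. It sets out from bromide 3, which is borylated (B2pin2, Pd(dppf)Cl2, KOAc, dioxane, 80 °C) to [3-(2-methylpropanoyloxy)-4-(4,4,5,5-tetramethyl-1,3,2-dioxaborolan-2-yl)phenyl]methyl pentanoate F2. This is coupled with commercial 2-bromoprop-2-en-1-ol (Pd(dppf)Cl2, CsF, dioxane, 70 °C) to come back at the allylic alcohol 6, which is acetylated as in step 4 to give 7.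

**Step 3** may lose the aryl isobutyrate to the basic fluoride at 80 °C, and the freed ortho-bromophenol couples poorly. The fallback changes the order of events so that no aryl ester is present during the coupling. It sets out from phenol 2, which is coupled with 4 under mild aqueous conditions (Pd(OAc)2, SPhos, K3PO4, THF/H2O, 40 °C) to (3-hydroxy-4-(prop-1-en-2-yl)phenyl)methyl pentanoate F3. This is acylated at once with 2-methylpropanoyl chloride (Et3N, DMAP, CH2Cl2, 0 °C) to come back at 5.

## Further compounds

F1 | step 5 | [4-[(2R)-2-(hydroxymethyl)oxiran-2-yl]-3-(2-methylpropanoyloxy)phenyl]methyl pentanoate | CCCCC(=O)OCc1ccc([C@@]2(CO)CO2)c(OC(=O)C(C)C)c1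
F2 | step 4 | [3-(2-methylpropanoyloxy)-4-(4,4,5,5-tetramethyl-1,3,2-dioxaborolan-2-yl)phenyl]methyl pentanoate | CCCCC(=O)OCc1ccc(B2OC(C)(C)C(C)(C)O2)c(OC(=O)C(C)C)c1
F3 | step 3 | (3-hydroxy-4-(prop-1-en-2-yl)phenyl)methyl pentanoate | CCCCC(=O)OCc1ccc(C(C)=C)c(O)c1
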